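**Fraction left.** Follow what remains of a species from one reading to a later one, not what has been made. These are the two flasks, Monday's readings and the question.

| flask | starting complex | incoming ligand | protic impurity | remark | time |
|---|---|---|---|---|---|
| Monday's | 1.5 M (fed, over 1.5 h) | 1.95 M | 0.75 M | run made earlier |  |
| flask | 1.5 M (fed, over 1.5 h) | 1.95 M | 1.50 M |  | 8.0 h |

Monday's run (percent of the starting complex charged)

| time / h | complex with one exchanged / % | complex with four exchanged / % | starting complex / % |
|---|---|---|---|
| 0.833 | 8.2 | 1.1 | 40.4 |
| 1.50 | 18.8 | 2.0 | 59.7 |
| 2.50 | 22.4 | 1.4 | 39.6 |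
| 3.00 | 24.2 | 0.6 | 37.2 |
| 4.00 | 22.3 | 0 | 32.1 |
| 5.00 | 21.5 | 0 | 28.8 |

(readings scatter by 1 percentage point)

- percentages count the whole charge, also what has not yet gone in
- no earlier run changes the charge of protic impurity; that part of a forecast is a guess

1. amount of complex with one exchanged in percent of the starting complex charged, at 1.5 h, 4.0 h and 8.0 h

**Two half-lives.** After the feed in Monday's run, starting complex falls from 39.6% at 2.50 h to 28.8% at 5.00 h. Reckoned as a pseudo-first-order decay, these two readings give a half-life of 5.44 h. In Monday's run complex with one exchanged falls from 24.2% at 3.00 h to 21.5% at 5.00 h. This gives its tail half-life, the time in which the amount left halves at the pace of the late readings: 11.7 h. It is a rough reading, since the fall is 2.7 percentage points and each reading scatters by 1 point.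

**My reckoning.** Complex with one exchanged is made from starting complex, and in Monday's readings its half-life is about twice that of its source. So I take the two paces as the ends of an estimated range for the new flask. From 4.0 h to 8.0 h, I estimate the fraction left of complex with one exchanged in the new flask between 60.1%, the source's pace, and 78.9%, Monday's own pace. The new flask carries twice the protic impurity, and no run shows its effect, so this is a guess.

**The forecast.** It gives 17%, 20% and 16%, expecting “a somewhat faster decline”. Its fraction left, 80.0%, stands slightly above the upper end of my range.

**The flask.** The new flask gives 17.2%, 17.1% and 11.4%.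

    starting complex + incoming ligand ⇌ leaving ligand + complex with one exchanged (K = 0.500, k = 8.60 × 10⁻⁵ L mol⁻¹ s⁻¹)
    complex with three exchanged + incoming ligand ⇌ leaving ligand + complex with four exchanged (K = 0.230, k = 6.00 × 10⁻⁵ L mol⁻¹ s⁻¹)
    complex with one exchanged + incoming ligand ⇌ leaving ligand + complex with two exchanged (K = 0.310, k = 9.10 × 10⁻⁵ L mol⁻¹ s⁻¹)
    protic impurity + starting complex → quenched substrate (k = 1.20 × 10⁻⁴ L mol⁻¹ s⁻¹)
    complex with two exchanged + incoming ligand ⇌ leaving ligand + complex with three exchanged (K = 0.380, k = 1.70 × 10⁻⁴ L mol⁻¹ s⁻¹)

From 4.0 h to 8.0 h the new flask keeps 66.7% of its complex with one exchanged, inside my range. In the new flask quenched substrate stands at 65.8% of the charge at 8.0 h. Carry Monday's tail half-life of 11.7 h forward from 11.4% over a further 8.0 h: it gives 7.10%, and the new flask holds 7.01% at 16.0 h.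

The runs stem from a simulated flask on assumed constants; scatter was added.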